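**Retrosynthetic overview**
The target is (2S)-7,4′-dihydroxy-6,8,3′-triprenylflavanone; the last step only frees the 4′-OH from a MOM ether.
Ring C is the only ring to be made and is closed last through the bond C4(carbonyl)–C4a(aryl): an aryllithium at C4a (from C4a–Br) attacks a Weinreb amide (C4) held by the O1–C2–C3 tether (Parham cyclization), and in the same flask the aryllithiums at C6 (ring A) and C3′ (ring B) are prenylated.
Enabling feature: every carbon substituent of rings A and B sits ortho or para to a phenolic oxygen (C4a, C6 and C8 are the three positions activated by O1 and the C7 oxygen of resorcinol ring A; C3′ is ortho to the C4′ oxygen), so each can be carried as a bromine atom; C4a is ortho to O1 and, once C8 holds its prenyl group, is the only metalated carbon that can reach C4 in a six-membered ring.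
The O1–C2 bond and the (2S) centre come from Mitsunobu inversion of an (R)-β-hydroxy Weinreb amide (asymmetric transfer hydrogenation of a β-keto ester from 3′-bromo-4′-hydroxyacetophenone) with C2v-symmetric 4,6-dibromo-2-prenylresorcinol.
That resorcinol comes from 2,4,6-tribromoresorcinol by exchange and prenylation of the bromine between the two oxygens; rings A and B are bought aromatic.

Key step: step 9

Assumption: the stereodescriptor of the target SMILES is read as (2S) at C2, the configuration of the natural flavanones; flavanone numbering (O1, C2–C4, C4a, C5–C8, C8a, primed numbers for ring B) is used throughout.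

**Route**

Step 1
Reactants: 1 2,4,6-tribromobenzene-1,3-diol (2,4,6-tribromoresorcinol)
Product: 2 1,3,5-tribromo-2,4-bis(methoxymethoxy)benzene
Conditions: NaH (2.4 equiv), MOMCl (2.6 equiv), DMF, 0 °C → rt
Reagents that add atoms: chloromethyl methyl ether (MOMCl), COCCl
Why: Williamson-type O-alkylation of the two equivalent, acidic phenols should give the bis-MOM ether, whose two acetal oxygens flank the central bromine and direct the exchange of step 2.

Step 2
Reactants: 2 1,3,5-tribromo-2,4-bis(methoxymethoxy)benzene
Product: 5 1,5-dibromo-2,4-bis(methoxymethoxy)-3-(3-methylbut-2-en-1-yl)benzene, via aryllithium 3 (not isolated), via arylcopper 4 (not isolated)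
Conditions: n-BuLi (1.05 equiv), THF, −78 °C; CuBr·SMe2 (1.1 equiv), −78 → −40 °C; prenyl bromide (1.5 equiv), −40 °C → rt
Reagents that add atoms: 1-bromo-3-methylbut-2-ene (prenyl bromide), CC(C)=CCBr
Why: Bromine–lithium exchange should take place at the bromine flanked by the two OMOM groups, because that aryllithium is stabilised inductively and by chelation from both ortho oxygens and any other aryllithium formed first equilibrates to it by aryl bromide/aryllithium exchange, and the derived arylcopper is then allylated by prenyl bromide at its unsubstituted α-carbon (copper-mediated SN2 allylation).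

Step 3
Reactants: 5 1,5-dibromo-2,4-bis(methoxymethoxy)-3-(3-methylbut-2-en-1-yl)benzene
Product: 6 4,6-dibromo-2-(3-methylbut-2-en-1-yl)benzene-1,3-diol
Conditions: p-TsOH·H2O (0.2 equiv), MeOH, 40 °C
Reagents that add atoms: none
Why: Acid-catalysed acetal exchange with methanol (MOM cleavage) should free both phenols, the mild acid and the bromine-deactivated phenols leaving the prenyl double bond uncyclised, and the C2v symmetry of the diol makes the later mono-etherification regiochemically unambiguous.

Step 4
Reactants: 7 1-(3-bromo-4-hydroxyphenyl)ethan-1-one (3′-bromo-4′-hydroxyacetophenone)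
Product: 8 1-[3-bromo-4-(methoxymethoxy)phenyl]ethan-1-one
Conditions: MOMCl (1.3 equiv), K2CO3 (1.5 equiv), acetone, rt
Reagents that add atoms: chloromethyl methyl ether (MOMCl), COCCl
Why: Williamson etherification of the phenoxide protects the ring B phenol as an acetal that survives hydride, Grignard, Mitsunobu and organolithium conditions and later chelates the ortho aryllithium.

Step 5
Reactants: 8 1-[3-bromo-4-(methoxymethoxy)phenyl]ethan-1-one
Product: 9 methyl 3-[3-bromo-4-(methoxymethoxy)phenyl]-3-oxopropanoate
Conditions: NaH (2.5 equiv), (MeO)2CO (5 equiv), toluene, 90 °C; then AcOH, 0 °C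
Reagents that add atoms: dimethyl carbonate, COC(=O)OC
Why: Crossed Claisen condensation, in which the sodium enolate of the methyl ketone is C-acylated by the non-enolisable dimethyl carbonate and the equilibrium is pulled over by deprotonation of the β-keto ester formed.

Step 6
Reactants: 9 methyl 3-[3-bromo-4-(methoxymethoxy)phenyl]-3-oxopropanoate
Product: 10 methyl (3R)-3-[3-bromo-4-(methoxymethoxy)phenyl]-3-hydroxypropanoate
Conditions: RuCl(p-cymene)[(R,R)-TsDPEN] (1 mol %), HCO2H/Et3N (5:2), DMF, 30 °C
Reagents that add atoms: none
Why: Noyori asymmetric transfer hydrogenation of the aryl ketone, in which the (R,R)-TsDPEN ruthenium hydride should deliver hydride to the Si face through the CH/π-organised six-membered transition state known for aryl ketones and so set the (3R) carbinol centre under catalyst control, the aryl bromide and the MOM ether being inert to the buffered medium.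

Step 7
Reactants: 10 methyl (3R)-3-[3-bromo-4-(methoxymethoxy)phenyl]-3-hydroxypropanoate
Product: 11 (3R)-3-[3-bromo-4-(methoxymethoxy)phenyl]-3-hydroxy-N-methoxy-N-methylpropanamide
Conditions: MeNHOMe·HCl (3 equiv), i-PrMgCl (6.5 equiv), THF, −20 → 0 °C; sat. aq. NH4Cl
Reagents that add atoms: N,O-dimethylhydroxylamine hydrochloride, CNOC.Cl
Why: Aminolysis of the ester by the magnesium amide of N,O-dimethylhydroxylamine (Weinreb amide formation) at low temperature, where retro-aldol cleavage and bromine–magnesium exchange are slow, and carried out before the etherification so that no base ever meets the elimination-prone β-aryloxy carbonyl compound.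

Step 8
Reactants: 11 (3R)-3-[3-bromo-4-(methoxymethoxy)phenyl]-3-hydroxy-N-methoxy-N-methylpropanamide; 6 4,6-dibromo-2-(3-methylbut-2-en-1-yl)benzene-1,3-diol (2.5 equiv, excess recovered)
Product: 12 (3S)-3-[3-bromo-4-(methoxymethoxy)phenyl]-3-[2,4-dibromo-5-hydroxy-6-(3-methylbut-2-en-1-yl)phenoxy]-N-methoxy-N-methylpropanamide
Conditions: PPh3 (1.3 equiv), DIAD (1.3 equiv), toluene, 0 °C → rt, high concentration
Reagents that add atoms: none
Why: Mitsunobu etherification, in which the acidic, bromine-flanked phenol of 6 displaces the benzylic alkoxyphosphonium group of 11 by SN2 with inversion ((R) to (S)), the meta-bromine on ring B and the non-polar solvent disfavouring ionisation at the benzylic carbon, the weakly acidic α-hydrogens of the Weinreb amide disfavouring elimination, and the excess of the symmetric diol (either hydroxyl gives the same ether) suppressing double etherification.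

Step 9
Reactants: 12 (3S)-3-[3-bromo-4-(methoxymethoxy)phenyl]-3-[2,4-dibromo-5-hydroxy-6-(3-methylbut-2-en-1-yl)phenoxy]-N-methoxy-N-methylpropanamide
Product: 15 (2S)-7-hydroxy-2-[4-(methoxymethoxy)-3-(3-methylbut-2-en-1-yl)phenyl]-6,8-bis(3-methylbut-2-en-1-yl)-2,3-dihydro-4H-chromen-4-one, via lithium hemiaminalate 13 (not isolated), via bis(arylcopper) hemiaminalate 14 (not isolated)
Conditions: t-BuLi (7.2 equiv), THF, −78 °C (12 added slowly to the base); CuBr·SMe2 (2.3 equiv), −78 → −40 °C; prenyl bromide (4 equiv), −40 → 0 °C; sat. aq. NH4Cl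
Reagents that add atoms: 1-bromo-3-methylbut-2-ene (prenyl bromide), CC(C)=CCBr
Why: One equivalent of t-BuLi deprotonates the C7 phenol and six more exchange all three bromines; the aryllithium at C4a, held next to the Weinreb amide by the O1–C2–C3 tether, adds to the amide carbonyl at −78 °C (Parham cyclization, 6-exo-trig, closing ring C through the C4–C4a bond) to give the chelated lithium hemiaminalate 13, which can neither collapse nor over-add before work-up. The two aryllithiums that cannot reach the amide (C6 on ring A, C3′ on ring B) are transmetalated to arylcopper species and allylated by prenyl bromide at its unsubstituted α-carbon, so that one flask forms three C–C bonds and replaces all three bromine atoms. The closest known reaction types are the halogen–lithium exchange/Weinreb amide cyclization of β-(2-bromoaryloxy) amides to 2-substituted chroman-4-ones and the copper-mediated prenylation of ortho-oxygenated aryllithiums. No new stereocenter remains in the product (the hemiaminal carbon becomes the C4 carbonyl on quench), and the C2 centre set in step 8 is not touched because exchange at −78 °C should outrun deprotonation at C3 and the ketone is released only at work-up. The selectivities needed are ring closure at C4a only, secured because C8, the other carbon ortho to O1, already carries its prenyl group and C6 and C3′ cannot reach C4; exchange ahead of t-BuLi addition to the amide, secured by inverse addition at low temperature; and C- over O-prenylation, secured by the low nucleophilicity of the doubly flanked lithium phenoxide in THF.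

Step 10
Reactants: 15 (2S)-7-hydroxy-2-[4-(methoxymethoxy)-3-(3-methylbut-2-en-1-yl)phenyl]-6,8-bis(3-methylbut-2-en-1-yl)-2,3-dihydro-4H-chromen-4-one
Product: 16 (2S)-7-hydroxy-2-[4-hydroxy-3-(3-methylbut-2-en-1-yl)phenyl]-6,8-bis(3-methylbut-2-en-1-yl)-2,3-dihydro-4H-chromen-4-one (target)
Conditions: HCl (0.5 M in MeOH), 0 °C → rt
Reagents that add atoms: none
Why: Acid-catalysed acetal exchange removes the last MOM ether at or below room temperature, conditions under which flavanones should keep their C2 configuration and ortho-prenylphenols are normally not cyclised to chromans.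

**Compound list**
1 | 2,4,6-tribromobenzene-1,3-diol | Oc1c(Br)cc(Br)c(O)c1Br | starting material
2 | 1,3,5-tribromo-2,4-bis(methoxymethoxy)benzene | COCOc1c(Br)cc(Br)c(OCOC)c1Br | intermediate
3 | [3,5-dibromo-2,6-bis(methoxymethoxy)phenyl]lithium | [Li]c1c(OCOC)c(Br)cc(Br)c1OCOC | intermediate (not isolated)
4 | [3,5-dibromo-2,6-bis(methoxymethoxy)phenyl]copper | [Cu]c1c(OCOC)c(Br)cc(Br)c1OCOC | intermediate (not isolated)
5 | 1,5-dibromo-2,4-bis(methoxymethoxy)-3-(3-methylbut-2-en-1-yl)benzene | COCOc1c(Br)cc(Br)c(OCOC)c1CC=C(C)C | intermediate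
6 | 4,6-dibromo-2-(3-methylbut-2-en-1-yl)benzene-1,3-diol | Oc1c(Br)cc(Br)c(O)c1CC=C(C)C | intermediate
7 | 1-(3-bromo-4-hydroxyphenyl)ethan-1-one | CC(=O)c1ccc(O)c(Br)c1 | starting material
8 | 1-[3-bromo-4-(methoxymethoxy)phenyl]ethan-1-one | CC(=O)c1ccc(OCOC)c(Br)c1 | intermediate
9 | methyl 3-[3-bromo-4-(methoxymethoxy)phenyl]-3-oxopropanoate | COC(=O)CC(=O)c1ccc(OCOC)c(Br)c1 | intermediate
10 | methyl (3R)-3-[3-bromo-4-(methoxymethoxy)phenyl]-3-hydroxypropanoate | COC(=O)C[C@@H](O)c1ccc(OCOC)c(Br)c1 | intermediate
11 | (3R)-3-[3-bromo-4-(methoxymethoxy)phenyl]-3-hydroxy-N-methoxy-N-methylpropanamide | CON(C)C(=O)C[C@@H](O)c1ccc(OCOC)c(Br)c1 | intermediate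
12 | (3S)-3-[3-bromo-4-(methoxymethoxy)phenyl]-3-[2,4-dibromo-5-hydroxy-6-(3-methylbut-2-en-1-yl)phenoxy]-N-methoxy-N-methylpropanamide | CON(C)C(=O)C[C@H](Oc1c(Br)cc(Br)c(O)c1CC=C(C)C)c1ccc(OCOC)c(Br)c1 | intermediate
13 | tetralithio hemiaminalate: (2S)-6-lithio-2-[3-lithio-4-(methoxymethoxy)phenyl]-4-[methoxy(methyl)amino]-8-(3-methylbut-2-en-1-yl)chromane-4,7-bis(olate) as its dilithium salt, either configuration at C4 | COCOc1ccc(cc1[Li])[C@@H]1CC(O[Li])(N(C)OC)c2cc([Li])c(O[Li])c(CC=C(C)C)c2O1 | intermediate (not isolated)
14 | the same hemiaminalate with copper in place of lithium at C6 and C3′ | COCOc1ccc(cc1[Cu])[C@@H]1CC(O[Li])(N(C)OC)c2cc([Cu])c(O[Li])c(CC=C(C)C)c2O1 | intermediate (not isolated)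
15 | (2S)-7-hydroxy-2-[4-(methoxymethoxy)-3-(3-methylbut-2-en-1-yl)phenyl]-6,8-bis(3-methylbut-2-en-1-yl)-2,3-dihydro-4H-chromen-4-one | CC(C)=CCc1cc([C@@H]2CC(=O)c3cc(CC=C(C)C)c(O)c(CC=C(C)C)c3O2)ccc1OCOC | intermediate
16 | (2S)-7-hydroxy-2-[4-hydroxy-3-(3-methylbut-2-en-1-yl)phenyl]-6,8-bis(3-methylbut-2-en-1-yl)-2,3-dihydro-4H-chromen-4-one | CC(C)=CCc1cc([C@@H]2CC(=O)c3cc(CC=C(C)C)c(O)c(CC=C(C)C)c3O2)ccc1O | target

**Step count and risks**
Total step count: 10 steps. Longest linear sequence: 7 steps (steps 4 to 10, from 7); the ring A branch (steps 1 to 3) joins at step 8.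

Most likely to fail, first: step 9. The triple exchange may stay incomplete, deprotonation at C3 may compete and expel the aryloxide, and the allylation of the two aryl–metal sites after ring closure may be incomplete, γ-selective or accompanied by O-allylation, so that mixtures form. The fallback sets out from 12 and comes back at 15, and separates ring closure from prenylation. The cyclised tetralithio species 13 is generated as in step 9, but its two aryllithium sites are quenched with 1,2-diiodoethane (fast and clean, no iodoetherification of the prenylphenoxide) to give, after work-up, (2S)-7-hydroxy-6-iodo-2-[3-iodo-4-(methoxymethoxy)phenyl]-8-(3-methylbut-2-en-1-yl)-2,3-dihydro-4H-chromen-4-one F1. A double Stille coupling of F1 with tributyl(3-methylbut-2-en-1-yl)stannane (Pd(PPh3)4, LiCl, DMF, 80 °C), under neutral conditions that should leave the C2 centre and the free phenol alone, then gives 15.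

Second: step 8. The β-hydroxy amide may dehydrate to the cinnamamide, the benzylic alkoxyphosphonium salt may ionise with erosion of enantiopurity, and the doubly ortho-substituted phenol may couple slowly or twice. The fallback sets out from 10 and 6 and comes back at 12; it makes the C2–O1 bond by SN2 opening of a β-lactone. Ester 10 is saponified (LiOH, THF/H2O, 0 °C) to (3R)-3-[3-bromo-4-(methoxymethoxy)phenyl]-3-hydroxypropanoic acid F2. This is closed by carboxyl activation (PhSO2Cl, pyridine, 0 °C; the carbinol C–O bond is not broken, so configuration is retained) to (4R)-4-[3-bromo-4-(methoxymethoxy)phenyl]oxetan-2-one F3. The monosodium salt of 6 (NaH, DMF, 0 °C → rt, 6 in excess) should open F3 at the benzylic carbon by alkyl–oxygen cleavage with inversion (acyl attack is reversible, alkyl attack is not) to give (3S)-3-[3-bromo-4-(methoxymethoxy)phenyl]-3-[2,4-dibromo-5-hydroxy-6-(3-methylbut-2-en-1-yl)phenoxy]propanoic acid F4. Carbodiimide coupling of F4 with MeNHOMe·HCl (EDC·HCl, HOBt, N-methylmorpholine, CH2Cl2) gives 12.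

Third: step 10. Protonation of a prenyl double bond next to a free phenol may lead to chroman formation, and prolonged acid may open and racemise the flavanone. The fallback sets out from 15 and comes back at 16, and avoids any Brønsted acid. TMSOTf/2,2′-bipyridyl (CH2Cl2, 0 °C) should convert the aryl MOM ether (and the free C7 phenol) into silyl ethers, giving (2S)-6,8-bis(3-methylbut-2-en-1-yl)-2-[3-(3-methylbut-2-en-1-yl)-4-(trimethylsilyloxy)phenyl]-7-(trimethylsilyloxy)-2,3-dihydro-4H-chromen-4-one F5. Neutral hydrolysis (H2O/THF, rt) then gives 16.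

**Further compounds**
F1 | step 9 | (2S)-7-hydroxy-6-iodo-2-[3-iodo-4-(methoxymethoxy)phenyl]-8-(3-methylbut-2-en-1-yl)-2,3-dihydro-4H-chromen-4-one | COCOc1ccc(cc1I)[C@@H]1CC(=O)c2cc(I)c(O)c(CC=C(C)C)c2O1
F2 | step 8 | (3R)-3-[3-bromo-4-(methoxymethoxy)phenyl]-3-hydroxypropanoic acid | OC(=O)C[C@@H](O)c1ccc(OCOC)c(Br)c1
F3 | step 8 | (4R)-4-[3-bromo-4-(methoxymethoxy)phenyl]oxetan-2-one | O=C1C[C@@H](O1)c1ccc(OCOC)c(Br)c1
F4 | step 8 | (3S)-3-[3-bromo-4-(methoxymethoxy)phenyl]-3-[2,4-dibromo-5-hydroxy-6-(3-methylbut-2-en-1-yl)phenoxy]propanoic acid | OC(=O)C[C@H](Oc1c(Br)cc(Br)c(O)c1CC=C(C)C)c1ccc(OCOC)c(Br)c1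
F5 | step 10 | (2S)-6,8-bis(3-methylbut-2-en-1-yl)-2-[3-(3-methylbut-2-en-1-yl)-4-(trimethylsilyloxy)phenyl]-7-(trimethylsilyloxy)-2,3-dihydro-4H-chromen-4-one | CC(C)=CCc1cc([C@@H]2CC(=O)c3cc(CC=C(C)C)c(O[Si](C)(C)C)c(CC=C(C)C)c3O2)ccc1O[Si](C)(C)C
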